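# Proposed total synthesis of 5,7-dihydroxy-6,8,3',4',5'-pentamethoxyflavone by aryne insertion into an arylpropiolic acid

## Structural features

The target is a flavone. Benzene ring A is fused through C4a and C8a to the 4-pyranone ring C, and ring C carries the 3,4,5-trimethoxyphenyl ring B on C2 by a single bond. There is no stereocenter, so no configuration has to be set and no stereocenters stand next to each other. Ring A is fully substituted: starting at C4a, which bears the carbonyl carbon C4, it carries C5–OH, C6–OMe, C7–OH, C8–OMe and C8a–O1, five oxygens in a row that alternate between free (or ring) oxygen and methyl ether. The fragile points are the phenols on a very electron-rich ring (oxidation to quinones, above all in polyhydroxy intermediates under base and air), the vinylogous ester of ring C (ring opening by hard nucleophiles, reduction of C2–C3) and, in the intermediates, the aryl–silicon bond, the ester and the benzyl ether. The real difficulty is to attach the acyl carbon C4 to C4a, which is hemmed in by two oxygen-bearing carbons, while keeping O5 and O7 distinct from the methylated O6 and O8. The plan exploits the fact that C4a and C8a are neighbours carrying an acyl carbon and an oxygen: a carboxylic acid can hand exactly these two groups to an aryne drawn across C4a–C8a, and an arylpropiolic acid brings C2, C3 and ring B with it, so that ring C closes in the same flask. Without C4 and O1, ring A is a 2,4-dimethoxyphloroglucinol whose central oxygen (O7) sits between two methoxy groups just as the hydroxyl of 2,6-dimethoxyphenol does; this local mirror symmetry is kept until silicon is placed on C4a.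

## Logic of the disconnections

19 from 18. The benzyl–O7 bond is cut. O7 must stay masked through bromination, organolithium, palladium and fluoride chemistry, and a benzyl ether does this and leaves under neutral conditions. The gain is that no intermediate carries two free phenols after step 8. The forward hydrogenolysis must stop before the C2–C3 double bond of ring C is reduced.

18 from 17. The acyl–O5 bond of the ester is cut. The ester is there for the key step, where an inductively withdrawing and bulky group on O5 is wanted; afterwards it is only a protecting group. The forward methanolysis must be mild enough to leave ring C closed.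

17 from 12 and 14. Three bonds are cut: O1–C2, C8a–O1 and C4a–C4. This removes ring C and the most crowded carbon–carbon bond of the molecule in one stroke and leaves two pieces of similar size. The forward step must put oxygen on C8a and the acyl group on C4a and not the reverse, the C4a anion must choose the right carbonyl, and ring closure must be 6-endo.

14 from 13. The bond between the carboxyl carbon (C4) and the alkyne carbon (C3) is cut, which leads to a terminal alkyne and a one-carbon electrophile. The forward step needs only a clean acetylide.

12 from 11. The S–O bond at the C8a oxygen is cut. Placing the leaving group last means that no earlier intermediate can release the aryne. The forward sulfonylation must leave the ester and the aryl–silicon bond alone.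

11 from 7 and 8. The C4a–Si bond is cut by returning silicon to a neighbouring oxygen, and the acyl–O5 bond is cut. In 7 the two oxygens beside the brominated carbon are equivalent; the forward silyl shift makes one of them an anion and leaves the other silylated, so they are differentiated without statistical monoprotection. The demand is that the shift is complete before the acyl chloride is added and that only the anionic oxygen is acylated.

7 from 6 and 6 from 5. Two O–Si bonds and then the C4a–Br bond are cut. The bromine marks the one free ring position and becomes the source of the C4a carbanion. The forward bromination must be faster than oxidation of the electron-rich diol.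

5 from 4 and 4 from 3. The C5–O and C8a–O bonds are cut back to C–B and then to C–Br. Both oxygens are introduced together because the two positions are equivalent. The forward steps must convert both positions completely and must not overoxidise 5.

3 from 2 and 2 from 1. The two C–Br bonds and the benzyl–O bond are cut. This reaches 1, which already holds O7 between the two methoxy groups; the symmetry of 1 to 7 means that every twofold reaction can give only one compound. The forward bromination must choose the two positions next to the methoxy groups over the central one.

## Other disconnections considered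

Alternative 1: Hindered nitrile oxide cycloaddition, with an isoxazole as masked diketone.
- **Cut:** C3–C4 and O1–C2, with C2, C3 and C4 stored in 3-[2,4,6-tris(benzyloxy)-3,5-dimethoxyphenyl]-5-(3,4,5-trimethoxyphenyl)isoxazole A1, whose N–O bond is broken later to uncover the 1,3-dicarbonyl.
- **Forward key step:** 1,3-dipolar cycloaddition of 2,4,6-tris(benzyloxy)-3,5-dimethoxybenzonitrile oxide A2 to alkyne 13. A2 would come from 1,3,5-tris(benzyloxy)-2,4-dimethoxybenzene A3 (5 after double benzylation) by formylation at its one free position, oxime formation and oxidation.
- **In favour:** a nitrile oxide with two ortho substituents should resist dimerisation, a terminal alkyne should give only the 3,5-disubstituted isoxazole, no metal is needed, and hydrogenation could break the N–O bond and remove all three benzyl groups together.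
- **Better than the chosen plan on regiochemistry:** the ring A part of A1 is symmetrical about the axis through C4a and C7, so either ortho oxygen gives the same flavone and the question of which aryne terminus is attacked never arises.
- **Against:** the cycloaddition closes no ring of the target. Ring C must be made afterwards from an enaminone or diketone carrying three free phenols, which is prone to oxidation. The dipole carbon lies between two benzyloxy groups, so the cycloaddition is expected to be slow.
- **Comparison:** the concerted cycloaddition is the more predictable key step. The chosen plan forms both bonds to ring A and ring C at once and never exposes a polyhydroxyaryl diketone. In step count the alternative (about ten from 1) is equal to or slightly shorter than the chosen twelve.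

Alternative 2: Carbon monoxide as C2 in a three-component ketone arylation.
- **Cut:** C2–C3 and C2–C1', with C2 arriving as carbon monoxide.
- **Forward key step:** zerovalent palladium (for instance from Pd(dba)2 and a chelating diphosphine) inserts into the C–I bond of 5-iodo-1,2,3-trimethoxybenzene A6, CO gives an aroylpalladium species, and the enolate of 1-[2,4,6-tris(benzyloxy)-3,5-dimethoxyphenyl]ethanone A5 is acylated at carbon. The product is 1-[2,4,6-tris(benzyloxy)-3,5-dimethoxyphenyl]-3-(3,4,5-trimethoxyphenyl)propane-1,3-dione A4; hydrogenolysis and acid cyclodehydration would follow.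
- **In favour:** two carbon–carbon bonds form in one convergent step at the right oxidation level, and A6 is commercial.
- **Better than the chosen plan on two points:** the symmetric ring A again removes any regiochemical question at ring closure, and the route is shorter (about nine steps from 1 through 5, A3 and A5).
- **Against:** no ring closes in the key step. A4 is more acidic than A5 and consumes base. Direct α-arylation without CO is a competing pathway. Acetylation of A3 with a Lewis acid may strip an ortho benzyl group. Pressurised CO is needed, and a trihydroxyaryl diketone must again be handled.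
- **Comparison:** the acylation occurs at an unhindered enolate carbon, whereas the chosen plan forms C4a–C4 intramolecularly at the crowded ring carbon. Both are reasonable answers to the same crowding, and the alternative is the more conservative one.

Alternative 3: Ring A from a squarate by cyclobutenone ring expansion.
- **Cut:** C8–C8a and, one step earlier, C5–C4a; ring A is assembled on a preformed pyranone.
- **Forward key step:** heating racemic 2-tert-butoxy-4-hydroxy-3-methoxy-4-[4-oxo-6-(3,4,5-trimethoxyphenyl)-4H-pyran-3-yl]cyclobut-2-en-1-one A8 should open the four-membered ring to a dienylketene, which closes by 6π electrocyclisation onto the pyranone and tautomerises to 7-tert-butoxy-5,8-dihydroxy-6-methoxy-2-(3,4,5-trimethoxyphenyl)-4H-chromen-4-one A7. A8 would be made from 3-tert-butoxy-4-methoxycyclobut-3-ene-1,2-dione A9 and the 3-metallated form of 5-iodo-2-(3,4,5-trimethoxyphenyl)-4H-pyran-4-one A10. Methylation of O8 and acid removal of the tert-butyl group would finish.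
- **In favour:** the hexasubstituted ring is built new, with four adjacent oxygens supplied by the squarate, by a reagent-free thermal step.
- **Equal or better than the chosen plan:** O5 and O8 emerge already differentiated (O5–H is hydrogen-bonded to C4=O), no C5 protecting group is needed, and the longest linear sequence is expected to be shorter.
- **Against:** the organometallic must add to the carbonyl of A9 next to the methoxy-bearing carbon, with only the size difference between methoxy and tert-butoxy to guide it. A metallated 4-pyranone is itself an electrophile and fragile. The hydroquinone A7 is easily oxidised to a quinone.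
- **Comparison:** both plans close one ring in the key step, one by a pericyclic cascade and one by a polar cascade. The alternative has its regiochemical risk at the squarate addition, the chosen plan at the aryne.

Key step: step 10

## Remarks on the design (made before the steps)

- **Structures checked:** in precursor 12 silicon sits on C4a, the triflate on C8a, the ester on O5 and the benzyl group on O7, which matches product 17 atom for atom. No structure needs correcting.
- **Desymmetrisation:** the two oxygens beside C4a are told apart by the silyl shift itself (one lithium phenoxide, one silyl ether), so the ester goes onto the only anionic oxygen and no statistical monoacylation of a symmetrical diol is needed.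
- **Order of functionalisation:** the ester is put on before the triflate. No intermediate then has a free phenol next to the silicon-bearing carbon while a triflate is on the ring; such a compound could pass silicon from carbon to oxygen under base and release the aryne early.
- **Choice of ester:** a sulfonate on O5 would bias the aryne more strongly, but the C4a anion next to it could expel it. A hindered carboxylate is therefore kept.
- **Assumption:** the aryne step is run under the conditions known for aryne insertion into carboxylic acids (CsF, THF, sealed tube, above 100 °C).

## Route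

Step 1
Reactants: 1 2,6-dimethoxyphenol (syringol)
Product: 2 2-(benzyloxy)-1,3-dimethoxybenzene
Conditions: BnBr, K2CO3, DMF, 60 °C
Reagents that add atoms: benzyl bromide, BrCc1ccccc1
Why: Williamson ether synthesis; the phenoxide lies between two methoxy groups, but a primary benzylic bromide in a dipolar aprotic solvent should alkylate it cleanly, and the benzyl ether then masks O7 up to the last step.

Step 2
Reactants: 2 2-(benzyloxy)-1,3-dimethoxybenzene
Product: 3 3-(benzyloxy)-1,5-dibromo-2,4-dimethoxybenzene
Conditions: NBS (2.1 equiv), MeCN, 0 °C → rt, dark
Reagents that add atoms: N-bromosuccinimide, O=C1CCC(=O)N1Br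
Why: Electrophilic aromatic bromination; each of the two equivalent positions next to a methoxy group is ortho to one methoxy and para to the other, whereas the central position is activated only by the benzyloxy group, which is twisted out of conjugation, so both bromines should enter at the future C5 and C8a.

Step 3
Reactants: 3 3-(benzyloxy)-1,5-dibromo-2,4-dimethoxybenzene
Product: 4 2,2'-[5-(benzyloxy)-4,6-dimethoxy-1,3-phenylene]bis(4,4,5,5-tetramethyl-1,3,2-dioxaborolane)
Conditions: B2pin2 (2.6 equiv), Pd(dppf)Cl2 (5 mol %), KOAc, 1,4-dioxane, 90 °C
Reagents that add atoms: bis(pinacolato)diboron, CC1(C)OB(OC1(C)C)B1OC(C)(C)C(C)(C)O1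
Why: Twofold Miyaura borylation; each C–Br bond has only one ortho substituent, and acetate is too weak a base to start Suzuki coupling between product and substrate.

Step 4
Reactants: 4 2,2'-[5-(benzyloxy)-4,6-dimethoxy-1,3-phenylene]bis(4,4,5,5-tetramethyl-1,3,2-dioxaborolane)
Product: 5 5-(benzyloxy)-4,6-dimethoxybenzene-1,3-diol
Conditions: H2O2 (30 % aq), NaOH, THF/H2O, 0 °C, under N2; then Na2S2O3, HCl to pH 3
Reagents that add atoms: hydrogen peroxide, OO
Why: Oxidation of arylboronates by 1,2-shift of the aryl group from boron to oxygen in the hydroperoxide ate complex, with retention of position; cold, oxygen-free conditions and a reductive acidic quench should protect the electron-rich diol from overoxidation.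

Step 5
Reactants: 5 5-(benzyloxy)-4,6-dimethoxybenzene-1,3-diol
Product: 6 5-(benzyloxy)-2-bromo-4,6-dimethoxybenzene-1,3-diol
Conditions: NBS (1.0 equiv), CH2Cl2/MeCN, −40 °C, dark
Reagents that add atoms: N-bromosuccinimide, O=C1CCC(=O)N1Br
Why: Electrophilic aromatic bromination at the only unsubstituted position of ring A, which is ortho to both hydroxyls and para to the benzyloxy group; low temperature and one equivalent should keep oxidation to quinones in check.

Step 6
Reactants: 6 5-(benzyloxy)-2-bromo-4,6-dimethoxybenzene-1,3-diol
Product: 7 1-(benzyloxy)-4-bromo-2,6-dimethoxy-3,5-bis[(trimethylsilyl)oxy]benzene (the bis-O-trimethylsilyl ether of 6)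
Conditions: HMDS, THF, 65 °C; evaporate to dryness
Reagents that add atoms: hexamethyldisilazane, C[Si](C)(C)N[Si](C)(C)C
Why: O-silylation of both phenols by silyl transfer from the disilazane with loss of ammonia; the moisture-sensitive product is freed from volatiles and taken on as obtained.

Step 7
Reactants: 7 1-(benzyloxy)-4-bromo-2,6-dimethoxy-3,5-bis[(trimethylsilyl)oxy]benzene; 8 pivaloyl chloride
Product: 11 3-(benzyloxy)-5-hydroxy-2,4-dimethoxy-6-(trimethylsilyl)phenyl pivalate, via lithium C-silyl phenoxide 9 (not isolated), via O-silyl aryl pivalate 10 (not isolated)
Conditions: n-BuLi, THF, −78 °C; then PivCl, DMAP (cat.), −78 °C → rt; then MeOH, aq NH4Cl, 0 °C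
Reagents that add atoms: pivaloyl chloride (compound 8), CC(C)(C)C(Cl)=O
Why: Bromine–lithium exchange gives an aryllithium between two silyl ethers, and a 1,3 oxygen-to-carbon silyl shift (retro-Brook rearrangement) puts silicon on C4a and leaves the single lithium phenoxide 9; this oxygen alone is acylated (10), and the labile aryl silyl ether is then methanolysed under near-neutral conditions that should spare the ester and the aryl–silicon bond.

Step 8
Reactants: 11 3-(benzyloxy)-5-hydroxy-2,4-dimethoxy-6-(trimethylsilyl)phenyl pivalate
Product: 12 3-(benzyloxy)-2,4-dimethoxy-5-(pivaloyloxy)-6-(trimethylsilyl)phenyl trifluoromethanesulfonate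
Conditions: Tf2O, pyridine, CH2Cl2, −78 → 0 °C
Reagents that add atoms: trifluoromethanesulfonic anhydride, O=S(=O)(OS(=O)(=O)C(F)(F)F)C(F)(F)F
Why: O-sulfonylation of a phenol with a weak amine base; because the ester is already in place, no free phenol is present once the triflate is on the ring, so a base-triggered carbon-to-oxygen silyl shift cannot release the aryne early.

Step 9
Reactants: 13 5-ethynyl-1,2,3-trimethoxybenzene
Product: 14 3-(3,4,5-trimethoxyphenyl)propiolic acid
Conditions: n-BuLi, THF, −78 °C; CO2; then aq HCl
Reagents that add atoms: carbon dioxide, O=C=O
Why: Deprotonation of the terminal alkyne and carboxylation of the lithium acetylide, a standard route to arylpropiolic acids.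

Step 10
Reactants: 12 3-(benzyloxy)-2,4-dimethoxy-5-(pivaloyloxy)-6-(trimethylsilyl)phenyl trifluoromethanesulfonate; 14 3-(3,4,5-trimethoxyphenyl)propiolic acid
Product: 17 7-(benzyloxy)-6,8-dimethoxy-4-oxo-2-(3,4,5-trimethoxyphenyl)-4H-chromen-5-yl pivalate, via ring A aryne 15 (not isolated), via cesium ynone phenoxide 16 (not isolated)
Conditions: CsF (4 equiv), THF, 125 °C, sealed tube
Reagents that add atoms: none
Why: Fluoride attacks silicon on C4a and triflate leaves from C8a, releasing aryne 15. The cesium carboxylate of 14 adds through oxygen to C8a, the aryl anion formed at C4a attacks the neighbouring aryl ester carbonyl, and the strained four-membered alkoxide opens to the ortho-acyl phenoxide 16; this is a net insertion of the aryne into the acid C–O bond, the known aryne route to ortho-hydroxyaryl ketones and, with arylpropiolic acids, to flavones. Ring C then closes by 6-endo-dig oxa-Michael addition of the phenoxide oxygen to the β-carbon of the ynone, and the vinyl anion at C3 takes the proton that the acid brought in; 5-exo-dig closure to an aurone would need attack at the α-carbon, against the polarisation of the ynone. No stereocenter is formed. The step needs oxygen on C8a and not on C4a: the C5 pivaloyloxy group is more inductively withdrawing than the C8 methoxy group, so the charge developing on C4a is the better stabilised and C8a is the more electrophilic terminus, the bulk of the ester also shields C4a, and the ether oxygens on C6 and C7 act on the two termini in opposite senses and should largely cancel. The C4a anion must also take the propiolate carbonyl and not the pivalate carbonyl, which the tert-butyl group and the greater electrophilicity of the alkynoate should secure. Acyl transfer must outrun protonation of the C4a anion, which is why the only proton in the flask is that of the acid and the mixture is heated.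

Step 11
Reactants: 17 7-(benzyloxy)-6,8-dimethoxy-4-oxo-2-(3,4,5-trimethoxyphenyl)-4H-chromen-5-yl pivalate
Product: 18 7-(benzyloxy)-5-hydroxy-6,8-dimethoxy-2-(3,4,5-trimethoxyphenyl)-4H-chromen-4-one
Conditions: K2CO3 (0.5 equiv), MeOH/THF, rt; then aq NH4Cl
Reagents that add atoms: none
Why: Base-catalysed transesterification of a phenolic ester with methanol; the 5-phenoxide next to the C4 carbonyl is a good leaving group, while the benzyl ether, the methyl ethers and ring C should be inert at room temperature.

Step 12
Reactants: 18 7-(benzyloxy)-5-hydroxy-6,8-dimethoxy-2-(3,4,5-trimethoxyphenyl)-4H-chromen-4-one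
Product: 19 5,7-dihydroxy-6,8,3',4',5'-pentamethoxyflavone
Conditions: H2 (1 atm), Pd/C (10 wt %), EtOAc/MeOH, rt
Reagents that add atoms: none
Why: Hydrogenolysis of a benzyl aryl ether; the C2–C3 double bond belongs to an aryl-substituted vinylogous ester and is reduced much more slowly, so the reaction is stopped once the benzyl ether is consumed.

## Compound list

1 | 2,6-dimethoxyphenol (syringol) | COc1cccc(OC)c1O | starting material
2 | 2-(benzyloxy)-1,3-dimethoxybenzene | COc1cccc(OC)c1OCc1ccccc1 | intermediate
3 | 3-(benzyloxy)-1,5-dibromo-2,4-dimethoxybenzene | COc1c(Br)cc(Br)c(OC)c1OCc1ccccc1 | intermediate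
4 | 2,2'-[5-(benzyloxy)-4,6-dimethoxy-1,3-phenylene]bis(4,4,5,5-tetramethyl-1,3,2-dioxaborolane) | COc1c(B2OC(C)(C)C(C)(C)O2)cc(B2OC(C)(C)C(C)(C)O2)c(OC)c1OCc1ccccc1 | intermediate
5 | 5-(benzyloxy)-4,6-dimethoxybenzene-1,3-diol | COc1c(O)cc(O)c(OC)c1OCc1ccccc1 | intermediate
6 | 5-(benzyloxy)-2-bromo-4,6-dimethoxybenzene-1,3-diol | COc1c(O)c(Br)c(O)c(OC)c1OCc1ccccc1 | intermediate
7 | 1-(benzyloxy)-4-bromo-2,6-dimethoxy-3,5-bis[(trimethylsilyl)oxy]benzene | COc1c(O[Si](C)(C)C)c(Br)c(O[Si](C)(C)C)c(OC)c1OCc1ccccc1 | intermediate
8 | pivaloyl chloride | CC(C)(C)C(Cl)=O | starting material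
9 | lithium 3-(benzyloxy)-2,4-dimethoxy-6-(trimethylsilyl)-5-[(trimethylsilyl)oxy]phenolate | COc1c([O-])c([Si](C)(C)C)c(O[Si](C)(C)C)c(OC)c1OCc1ccccc1.[Li+] | intermediate (not isolated)
10 | 3-(benzyloxy)-2,4-dimethoxy-6-(trimethylsilyl)-5-[(trimethylsilyl)oxy]phenyl pivalate | COc1c(OC(=O)C(C)(C)C)c([Si](C)(C)C)c(O[Si](C)(C)C)c(OC)c1OCc1ccccc1 | intermediate (not isolated)
11 | 3-(benzyloxy)-5-hydroxy-2,4-dimethoxy-6-(trimethylsilyl)phenyl pivalate | COc1c(OCc2ccccc2)c(OC)c(OC(=O)C(C)(C)C)c([Si](C)(C)C)c1O | intermediate
12 | 3-(benzyloxy)-2,4-dimethoxy-5-(pivaloyloxy)-6-(trimethylsilyl)phenyl trifluoromethanesulfonate | COc1c(OCc2ccccc2)c(OC)c(OC(=O)C(C)(C)C)c([Si](C)(C)C)c1OS(=O)(=O)C(F)(F)F | intermediate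
13 | 5-ethynyl-1,2,3-trimethoxybenzene | C#Cc1cc(OC)c(OC)c(OC)c1 | starting material
14 | 3-(3,4,5-trimethoxyphenyl)propiolic acid | COc1cc(C#CC(=O)O)cc(OC)c1OC | intermediate
15 | 3-(benzyloxy)-2,4-dimethoxy-5,6-didehydrophenyl pivalate (ring A aryne across C4a–C8a) | COC1=C(OCc2ccccc2)C(OC)=C(OC(=O)C(C)(C)C)C#C1 | intermediate (not isolated)
16 | cesium 3-(benzyloxy)-2,4-dimethoxy-5-(pivaloyloxy)-6-[3-(3,4,5-trimethoxyphenyl)prop-2-ynoyl]phenolate | COc1cc(C#CC(=O)c2c(OC(=O)C(C)(C)C)c(OC)c(OCc3ccccc3)c(OC)c2[O-])cc(OC)c1OC.[Cs+] | intermediate (not isolated)
17 | 7-(benzyloxy)-6,8-dimethoxy-4-oxo-2-(3,4,5-trimethoxyphenyl)-4H-chromen-5-yl pivalate | COc1cc(-c2cc(=O)c3c(OC(=O)C(C)(C)C)c(OC)c(OCc4ccccc4)c(OC)c3o2)cc(OC)c1OC | intermediate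
18 | 7-(benzyloxy)-5-hydroxy-6,8-dimethoxy-2-(3,4,5-trimethoxyphenyl)-4H-chromen-4-one | COc1cc(-c2cc(=O)c3c(O)c(OC)c(OCc4ccccc4)c(OC)c3o2)cc(OC)c1OC | intermediate
19 | 5,7-dihydroxy-6,8,3',4',5'-pentamethoxyflavone | COc1cc(-c2cc(=O)c3c(O)c(OC)c(O)c(OC)c3o2)cc(OC)c1OC | target

## Step count and least certain steps

Total step count: 12. Longest linear sequence: 11 steps (steps 1 to 8 and 10 to 12); step 9 is a one-step side branch.

**Step 10 (key step).**
- What may go wrong: addition of the carboxylate at the wrong aryne terminus, because the electronic difference between an acyloxy and a methoxy neighbour is modest. The C4a anion may also be captured by a proton or by the pivalate carbonyl before it reaches the propiolate carbonyl, and the propiolate may decarboxylate thermally before it meets the aryne.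
- Fallback (organolithium acylation in place of aryne insertion; sets out from 6 and 14, returns at 18, so step 11 is skipped): 6 would be protected with MOMCl and i-Pr2NEt as 1-(benzyloxy)-4-bromo-2,6-dimethoxy-3,5-bis(methoxymethoxy)benzene F1. 14 would be converted through its acid chloride into N-methoxy-N-methyl-3-(3,4,5-trimethoxyphenyl)prop-2-ynamide F2. Bromine–lithium exchange on F1 (n-BuLi, THF, −78 °C) and addition to F2 should give 1-[4-(benzyloxy)-3,5-dimethoxy-2,6-bis(methoxymethoxy)phenyl]-3-(3,4,5-trimethoxyphenyl)prop-2-yn-1-one F3. HCl in MeOH should remove both acetals to give 1-[4-(benzyloxy)-2,6-dihydroxy-3,5-dimethoxyphenyl]-3-(3,4,5-trimethoxyphenyl)prop-2-yn-1-one F4. F4 should close by 6-endo-dig oxa-Michael addition (K2CO3, acetone, if closure is not spontaneous) to 18. Because F4 is symmetrical about its aryl–carbonyl axis, either hydroxyl gives the same flavone.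

**Step 5.**
- What may go wrong: oxidation of the electron-rich para-alkoxyphenol ring to a quinone in competition with substitution.
- Fallback (directed ortho-metalation in place of electrophilic substitution; sets out from 5, returns at 6): 5 would be protected with MOMCl and i-Pr2NEt as 3-(benzyloxy)-2,4-dimethoxy-1,5-bis(methoxymethoxy)benzene F5. Lithiation between the two acetal oxygens (n-BuLi, THF, 0 °C) and quenching with 1,2-dibromotetrafluoroethane should give 1-(benzyloxy)-4-bromo-2,6-dimethoxy-3,5-bis(methoxymethoxy)benzene F1, the same compound as in the fallback to step 10. HCl in MeOH would then release 6.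

**Step 7.**
- What may go wrong: incomplete O-acylation of the crowded lithium phenoxide by the hindered acid chloride, and cleavage of the aryl–silicon bond (ipso-protodesilylation of a very electron-rich arylsilane) while the silyl ether is removed.
- Fallback (triflate first, ester last; sets out from 7, returns at 12, bypassing 11): 9 would be generated as before and quenched with Tf2O at −78 °C. Cleavage of the remaining silyl ether on work-up should give 3-(benzyloxy)-5-hydroxy-2,4-dimethoxy-6-(trimethylsilyl)phenyl trifluoromethanesulfonate F6. Its neutral phenol would be acylated with PivCl, pyridine and catalytic DMAP in CH2Cl2 at 0 °C to give 12. The triflated ring is less electron-rich and so less prone to lose silicon. Only weak amine bases may be used, because the phenoxide of F6 could shift silicon to oxygen and release the aryne.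

**Step 3.**
- What may go wrong: stalling after the first carbon–boron bond, or protodebromination, on an electron-rich substrate.
- Fallback (direct carbon–oxygen coupling in place of borylation and oxidation; sets out from 3, returns at 5, bypassing 4): palladium-catalysed hydroxylation with KOH, Pd2(dba)3 and t-BuXPhos in 1,4-dioxane/H2O at 100 °C, followed by acidification. This fallback makes no new compound (F0).

**Step 12.**
- What may go wrong: reduction of the C2–C3 double bond of ring C along with, or in place of, cleavage of the benzyl ether.
- Fallback (Lewis-acid ether cleavage in place of hydrogenolysis; sets out from 18, returns at 19): BCl3 with pentamethylbenzene as cation scavenger in CH2Cl2 at −78 °C. This fallback makes no new compound (F0).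

## Further compounds

F1 | step 10 | 1-(benzyloxy)-4-bromo-2,6-dimethoxy-3,5-bis(methoxymethoxy)benzene | COCOc1c(Br)c(OCOC)c(OC)c(OCc2ccccc2)c1OC
F2 | step 10 | N-methoxy-N-methyl-3-(3,4,5-trimethoxyphenyl)prop-2-ynamide | COc1cc(C#CC(=O)N(C)OC)cc(OC)c1OC
F3 | step 10 | 1-[4-(benzyloxy)-3,5-dimethoxy-2,6-bis(methoxymethoxy)phenyl]-3-(3,4,5-trimethoxyphenyl)prop-2-yn-1-one | COCOc1c(C(=O)C#Cc2cc(OC)c(OC)c(OC)c2)c(OCOC)c(OC)c(OCc2ccccc2)c1OC
F4 | step 10 | 1-[4-(benzyloxy)-2,6-dihydroxy-3,5-dimethoxyphenyl]-3-(3,4,5-trimethoxyphenyl)prop-2-yn-1-one | COc1cc(C#CC(=O)c2c(O)c(OC)c(OCc3ccccc3)c(OC)c2O)cc(OC)c1OC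
F5 | step 5 | 3-(benzyloxy)-2,4-dimethoxy-1,5-bis(methoxymethoxy)benzene | COCOc1cc(OCOC)c(OC)c(OCc2ccccc2)c1OC
F6 | step 7 | 3-(benzyloxy)-5-hydroxy-2,4-dimethoxy-6-(trimethylsilyl)phenyl trifluoromethanesulfonate | COc1c(OCc2ccccc2)c(OC)c(O)c([Si](C)(C)C)c1OS(=O)(=O)C(F)(F)F
F0 | step 3 | none | none
F0 | step 12 | none | none
A1 | alternative 1 | 3-[2,4,6-tris(benzyloxy)-3,5-dimethoxyphenyl]-5-(3,4,5-trimethoxyphenyl)isoxazole | COc1cc(-c2cc(-c3c(OCc4ccccc4)c(OC)c(OCc4ccccc4)c(OC)c3OCc3ccccc3)no2)cc(OC)c1OC
A2 | alternative 1 | 2,4,6-tris(benzyloxy)-3,5-dimethoxybenzonitrile oxide | COc1c(OCc2ccccc2)c(C#[N+][O-])c(OCc2ccccc2)c(OC)c1OCc1ccccc1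
A3 | alternative 1 | 1,3,5-tris(benzyloxy)-2,4-dimethoxybenzene | COc1c(OCc2ccccc2)cc(OCc2ccccc2)c(OC)c1OCc1ccccc1
A4 | alternative 2 | 1-[2,4,6-tris(benzyloxy)-3,5-dimethoxyphenyl]-3-(3,4,5-trimethoxyphenyl)propane-1,3-dione | COc1cc(C(=O)CC(=O)c2c(OCc3ccccc3)c(OC)c(OCc3ccccc3)c(OC)c2OCc2ccccc2)cc(OC)c1OC
A5 | alternative 2 | 1-[2,4,6-tris(benzyloxy)-3,5-dimethoxyphenyl]ethanone | COc1c(OCc2ccccc2)c(C(C)=O)c(OCc2ccccc2)c(OC)c1OCc1ccccc1
A6 | alternative 2 | 5-iodo-1,2,3-trimethoxybenzene | COc1cc(I)cc(OC)c1OC
A7 | alternative 3 | 7-tert-butoxy-5,8-dihydroxy-6-methoxy-2-(3,4,5-trimethoxyphenyl)-4H-chromen-4-one | COc1cc(-c2cc(=O)c3c(O)c(OC)c(OC(C)(C)C)c(O)c3o2)cc(OC)c1OC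
A8 | alternative 3 | 2-tert-butoxy-4-hydroxy-3-methoxy-4-[4-oxo-6-(3,4,5-trimethoxyphenyl)-4H-pyran-3-yl]cyclobut-2-en-1-one (racemic) | COC1=C(OC(C)(C)C)C(=O)C1(O)c1coc(-c2cc(OC)c(OC)c(OC)c2)cc1=O
A9 | alternative 3 | 3-tert-butoxy-4-methoxycyclobut-3-ene-1,2-dione | COC1=C(OC(C)(C)C)C(=O)C1=O
A10 | alternative 3 | 5-iodo-2-(3,4,5-trimethoxyphenyl)-4H-pyran-4-one | COc1cc(-c2cc(=O)c(I)co2)cc(OC)c1OC
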